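The route rests on disconnecting the aryl ether bond O1–C8a in ring C of the upper epicatechin unit. The precursor is an open-chain, all-syn 2-benzyloxy-1,3-diol carrying a 2-fluoro-4,6-bis(benzyloxy)phenyl group at the future C4; the alkoxide at the future C2 displaces fluoride at C8a (reverse-polarity SNAr) and closes ring C in one operation without touching the C2–O or C3–O bonds, so the 2,3-cis array set by an Evans glycolate aldol is transcribed intact. The step exploits that C8a of ring A is meta to both O5 and O7 and therefore not deactivated by them. The resulting flavan-3,4-diol derivative is then joined, leucocyanidin-style, through C4 to C8 of an epicatechin-derived 4β-carboxymethyl lower unit.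

Key step: step 11

Remark: the target is read as epicatechin-(4β→8)-4β-(carboxymethyl)epicatechin (both units 2R,3R, both C4 substituents trans to O3); flavan numbering is used for ring atoms throughout, also for the atoms of open-chain precursors that become them.

Step 1
Reactants: 1 (−)-epicatechin
Product: 2 5,7,3',4'-tetra-O-benzylepicatechin
Conditions: BnBr (4.4 equiv), K2CO3, DMF, 0 °C to rt
Reagents that add atoms: benzyl bromide, BrCc1ccccc1
Why: Williamson ether synthesis in which K2CO3 deprotonates only the four phenols, so the secondary 3-OH should stay free and no stereocenter is touched.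

Step 2
Reactants: 2 5,7,3',4'-tetra-O-benzylepicatechin
Product: 4 4β-(2-ethoxyethoxy)-5,7,3',4'-tetra-O-benzylepicatechin, via C4 cation hydroquinonate ion pair 3 (not isolated)
Conditions: DDQ (2 equiv), 2-ethoxyethanol (5 equiv), CH2Cl2, rt
Reagents that add atoms: 2-ethoxyethanol, CCOCCO
Why: DDQ benzylic oxidation (hydride abstraction at C4, the cation being stabilised by O5 and O7 of ring A and paired with the hydroquinone monoanion) followed by capture of the alcohol anti to the axial 3-OH, which should set the 4β ether.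

Step 3
Reactants: 4 4β-(2-ethoxyethoxy)-5,7,3',4'-tetra-O-benzylepicatechin
Product: 6 methyl [(2R,3R,4S)-5,7-bis(benzyloxy)-2-[3,4-bis(benzyloxy)phenyl]-3-hydroxychroman-4-yl]acetate, via C4 cation triflate 5 (not isolated)
Conditions: 1-(tert-butyldimethylsilyloxy)-1-methoxyethene (3 equiv), TMSOTf (0.2 equiv), CH2Cl2, −78 °C; sat. aq. NaHCO3 quench
Reagents that add atoms: 1-(tert-butyldimethylsilyloxy)-1-methoxyethene, C=C(OC)O[Si](C)(C)C(C)(C)C
Why: Mukaiyama-type SN1 alkylation in which the silyl triflate activates the 4-ether oxygen, C4 ionises to the cation triflate and the silyl ketene acetal attacks on the β-face, anti to the axial 3-OH, which should give the 3,4-trans (4β) acetate side chain.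

Step 4
Reactants: 7 1,3,5-trifluorobenzene
Product: 9 1,3-bis(benzyloxy)-5-fluorobenzene, via 1-(benzyloxy)-3,5-difluorobenzene 8 (not isolated)
Conditions: BnOH (2.05 equiv), NaH (2.1 equiv), NMP, 0 °C then 80 °C
Reagents that add atoms: benzyl alcohol, OCc1ccccc1
Why: Twofold SNAr by benzyl oxide, each fluorine being activated inductively by the meta fluorines, while the third displacement on the now electron-rich ring should be slow enough to stop at the bis-ether.

Step 5
Reactants: 9 1,3-bis(benzyloxy)-5-fluorobenzene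
Product: 10 1,5-bis(benzyloxy)-2-bromo-3-fluorobenzene
Conditions: NBS (1.0 equiv), MeCN, 0 °C
Reagents that add atoms: N-bromosuccinimide, O=C1CCC(=O)N1Br
Why: Electrophilic aromatic bromination should occur para to one benzyloxy group and ortho to the other at the position flanked by the small fluorine, which is less hindered than the position between the two benzyloxy groups.

Step 6
Reactants: 11 (S)-4-benzyloxazolidin-2-one; 12 (benzyloxy)acetyl chloride
Product: 14 (S)-4-benzyl-3-[(benzyloxy)acetyl]oxazolidin-2-one, via N-lithio oxazolidinone 13 (not isolated)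
Conditions: n-BuLi, THF, −78 °C; then 12, −78 to 0 °C
Reagents that add atoms: none
Why: N-acylation of the lithiated oxazolidinone by the acid chloride, which does not involve the auxiliary stereocenter.

Step 7
Reactants: 14 (S)-4-benzyl-3-[(benzyloxy)acetyl]oxazolidin-2-one; 15 3,4-bis(benzyloxy)benzaldehyde
Product: 17 (S)-4-benzyl-3-[(2S,3R)-2-(benzyloxy)-3-[3,4-bis(benzyloxy)phenyl]-3-hydroxypropanoyl]oxazolidin-2-one, via Z dibutylboron enolate 16 (not isolated)
Conditions: Bu2BOTf, Et3N, CH2Cl2, −78 to 0 °C; then 15, −78 to 0 °C; pH 7 buffer, MeOH, H2O2, 0 °C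
Reagents that add atoms: none
Why: Evans syn-aldol reaction through a chair Zimmerman–Traxler transition state of the Z boron enolate, the auxiliary benzyl group shielding one face, which should set the syn (2S,3R) benzyloxy/hydroxy pair that becomes C3 and C2 of the upper unit.

Step 8
Reactants: 17 (S)-4-benzyl-3-[(2S,3R)-2-(benzyloxy)-3-[3,4-bis(benzyloxy)phenyl]-3-hydroxypropanoyl]oxazolidin-2-one
Product: 18 (2S,3R)-2-(benzyloxy)-3-[3,4-bis(benzyloxy)phenyl]-3-hydroxy-N-methoxy-N-methylpropanamide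
Conditions: MeONHMe·HCl, AlMe3, CH2Cl2, −20 °C to rt; aq. HCl work-up
Reagents that add atoms: N,O-dimethylhydroxylamine hydrochloride, CNOC.Cl
Why: Aluminium amide aminolysis of the exocyclic imide carbonyl (Weinreb amide formation), assisted by the free β-hydroxyl, should release the auxiliary without epimerisation.

Step 9
Reactants: 10 1,5-bis(benzyloxy)-2-bromo-3-fluorobenzene; 18 (2S,3R)-2-(benzyloxy)-3-[3,4-bis(benzyloxy)phenyl]-3-hydroxy-N-methoxy-N-methylpropanamide
Product: 20 (2S,3R)-2-(benzyloxy)-1-[2,4-bis(benzyloxy)-6-fluorophenyl]-3-[3,4-bis(benzyloxy)phenyl]-3-hydroxypropan-1-one, via aryllithium 19 (not isolated)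
Conditions: 10 (2.5 equiv), n-BuLi (2.4 equiv), THF, −78 °C; then 18, −78 °C; aq. NH4Cl
Reagents that add atoms: none
Why: Bromine–lithium exchange followed by Weinreb ketone synthesis, in which the chelated tetrahedral adduct should prevent over-addition, one equivalent of the aryllithium is spent on the hydroxyl, and −78 °C should keep the ortho-fluoroaryllithium from losing LiF.

Step 10
Reactants: 20 (2S,3R)-2-(benzyloxy)-1-[2,4-bis(benzyloxy)-6-fluorophenyl]-3-[3,4-bis(benzyloxy)phenyl]-3-hydroxypropan-1-one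
Product: 22 (1S,2S,3R)-2-(benzyloxy)-1-[2,4-bis(benzyloxy)-6-fluorophenyl]-3-[3,4-bis(benzyloxy)phenyl]propane-1,3-diol, via diethylborinate chelate 21 (not isolated)
Conditions: Et2BOMe, THF/MeOH 4:1, −78 °C; NaBH4; AcOH quench, evaporation from MeOH
Reagents that add atoms: none
Why: Narasaka–Prasad reduction, in which hydride attacks the six-membered boron chelate axially, should give the 1,3-syn diol and thus the all-syn triad; the new carbinol center (future C4) is erased again in step 12, so its control only serves homogeneity.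

Step 11
Reactants: 22 (1S,2S,3R)-2-(benzyloxy)-1-[2,4-bis(benzyloxy)-6-fluorophenyl]-3-[3,4-bis(benzyloxy)phenyl]propane-1,3-diol
Product: 24 (2R,3R,4S)-3,5,7-tris(benzyloxy)-2-[3,4-bis(benzyloxy)phenyl]chroman-4-ol, via dipotassium dialkoxide 23 (not isolated)
Conditions: KH (2.5 equiv), 18-crown-6, THF/DMPU, 0 to 60 °C; H2O quench
Reagents that add atoms: none
Why: KH converts both hydroxyls into alkoxides and the alkoxide on the carbon bearing ring B attacks the fluorine-bearing carbon of ring A in an addition–elimination (SNAr) through a Meisenheimer-type transition structure, fluoride being the best leaving group for this mechanism. The closest known reaction type is the intramolecular SNAr etherification of 3-(2-fluoroaryl)propanols to chromans, the reverse-polarity way of closing the pyran ring of flavans. Ring C is closed in a formally 6-exo-trig mode at the ipso carbon (the negative charge is pushed onto C8, C6 and C4a of ring A), which forms the O1–C8a aryl ether bond. No new stereocenter arises, and C2, C3 and C4 keep the configurations set in steps 7 and 10 because no bond to any of them is broken, so the 2,3-cis relationship that a cationic closure at C2 would erode is preserved. The step needs chemoselectivity among the oxygens, which the substrate secures: O3 is blocked as its benzyl ether, so the competing 5-exo closure to a dihydrobenzofuran is excluded, and the C4 alkoxide could only form a strained four-membered ring. The ipso carbon lies meta to both benzyloxy groups, which therefore act on it only by induction, so that an otherwise electron-rich ring should still accept the alkoxide.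

Step 12
Reactants: 24 (2R,3R,4S)-3,5,7-tris(benzyloxy)-2-[3,4-bis(benzyloxy)phenyl]chroman-4-ol; 6 methyl [(2R,3R,4S)-5,7-bis(benzyloxy)-2-[3,4-bis(benzyloxy)phenyl]-3-hydroxychroman-4-yl]acetate
Product: 26 methyl ester of 3,5,7,3',4'-penta-O-benzylepicatechin-(4β→8)-5,7,3',4'-tetra-O-benzyl-4β-(carboxymethyl)epicatechin, via upper-unit C4 cation triflate 25 (not isolated)
Conditions: 6 (3 equiv), TMSOTf (0.2 equiv), 4 Å molecular sieves, CH2Cl2, −78 to −30 °C; Et3N quench
Reagents that add atoms: none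
Why: Lewis acid-promoted dehydrative Friedel–Crafts alkylation in the manner of the leucocyanidin condensation, in which the ionised C4 is attacked by C8 of the excess lower unit (its most nucleophilic position) anti to the axial 3-benzyloxy group, which should set the 4β (3,4-trans, 4R) interflavan bond.

Step 13
Reactants: 26 methyl ester of 3,5,7,3',4'-penta-O-benzylepicatechin-(4β→8)-5,7,3',4'-tetra-O-benzyl-4β-(carboxymethyl)epicatechin
Product: 27 3,5,7,3',4'-penta-O-benzylepicatechin-(4β→8)-5,7,3',4'-tetra-O-benzyl-4β-(carboxymethyl)epicatechin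
Conditions: LiOH·H2O, THF/MeOH/H2O, rt; then dilute HCl to pH 4, 0 °C
Reagents that add atoms: lithium hydroxide, [Li+].[OH-]
Why: Saponification of the unhindered methyl ester, to which the benzyl ethers, the free 3-OH (trans to the side chain, so no lactone) and the interflavan bond should be inert.

Step 14
Reactants: 27 3,5,7,3',4'-penta-O-benzylepicatechin-(4β→8)-5,7,3',4'-tetra-O-benzyl-4β-(carboxymethyl)epicatechin
Product: 28 epicatechin-(4β→8)-4β-(carboxymethyl)epicatechin (CNP0190976.1)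
Conditions: H2 (1 atm), Pd(OH)2 on carbon, THF/MeOH/H2O, rt
Reagents that add atoms: none
Why: Catalytic hydrogenolysis should cleave the eight aryl benzyl ethers and the secondary benzyl ether at O3 of the upper unit under neutral conditions, leaving the acid-labile interflavan bond and all six stereocenters untouched.

Compound list
1 | (−)-epicatechin, (2R,3R)-2-(3,4-dihydroxyphenyl)chromane-3,5,7-triol | C1c2c(O)cc(O)cc2O[C@H](c2ccc(O)c(O)c2)[C@@H]1O | starting material
2 | 5,7,3',4'-tetra-O-benzylepicatechin | C1c2c(OCc3ccccc3)cc(OCc3ccccc3)cc2O[C@H](c2ccc(OCc3ccccc3)c(OCc3ccccc3)c2)[C@@H]1O | intermediate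
3 | C4 benzylic cation of 2 (3-OH free) as ion pair with 2,3-dichloro-5,6-dicyano-4-hydroxyphenolate | [CH+]1c2c(OCc3ccccc3)cc(OCc3ccccc3)cc2O[C@H](c2ccc(OCc3ccccc3)c(OCc3ccccc3)c2)[C@@H]1O.[O-]c1c(Cl)c(Cl)c(O)c(C#N)c1C#N | intermediate (not isolated)
4 | 4β-(2-ethoxyethoxy)-5,7,3',4'-tetra-O-benzylepicatechin, (2R,3R,4S) | CCOCCO[C@H]1c2c(OCc3ccccc3)cc(OCc3ccccc3)cc2O[C@H](c2ccc(OCc3ccccc3)c(OCc3ccccc3)c2)[C@@H]1O | intermediate
5 | C4 benzylic cation of tetra-O-benzylepicatechin (3-OH free) as its trifluoromethanesulfonate | [CH+]1c2c(OCc3ccccc3)cc(OCc3ccccc3)cc2O[C@H](c2ccc(OCc3ccccc3)c(OCc3ccccc3)c2)[C@@H]1O.[O-]S(=O)(=O)C(F)(F)F | intermediate (not isolated)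
6 | methyl [(2R,3R,4S)-5,7-bis(benzyloxy)-2-[3,4-bis(benzyloxy)phenyl]-3-hydroxychroman-4-yl]acetate | COC(=O)C[C@H]1c2c(OCc3ccccc3)cc(OCc3ccccc3)cc2O[C@H](c2ccc(OCc3ccccc3)c(OCc3ccccc3)c2)[C@@H]1O | intermediate
7 | 1,3,5-trifluorobenzene | Fc1cc(F)cc(F)c1 | starting material
8 | 1-(benzyloxy)-3,5-difluorobenzene | Fc1cc(F)cc(OCc2ccccc2)c1 | intermediate (not isolated)
9 | 1,3-bis(benzyloxy)-5-fluorobenzene | Fc1cc(OCc2ccccc2)cc(OCc2ccccc2)c1 | intermediate
10 | 1,5-bis(benzyloxy)-2-bromo-3-fluorobenzene | Fc1cc(OCc2ccccc2)cc(OCc2ccccc2)c1Br | intermediate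
11 | (S)-4-benzyloxazolidin-2-one | O=C1OC[C@H](Cc2ccccc2)N1 | starting material
12 | (benzyloxy)acetyl chloride | O=C(Cl)COCc1ccccc1 | starting material
13 | N-lithio derivative of 11 | O=C1OC[C@H](Cc2ccccc2)N1[Li] | intermediate (not isolated)
14 | (S)-4-benzyl-3-[(benzyloxy)acetyl]oxazolidin-2-one | O=C1OC[C@H](Cc2ccccc2)N1C(=O)COCc1ccccc1 | intermediate
15 | 3,4-bis(benzyloxy)benzaldehyde | O=Cc1ccc(OCc2ccccc2)c(OCc2ccccc2)c1 | starting material
16 | Z dibutylboron enolate of 14 (O–B and OBn cis) | O=C1OC[C@H](Cc2ccccc2)N1C(/OB(CCCC)CCCC)=C/OCc1ccccc1 | intermediate (not isolated)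
17 | (S)-4-benzyl-3-[(2S,3R)-2-(benzyloxy)-3-[3,4-bis(benzyloxy)phenyl]-3-hydroxypropanoyl]oxazolidin-2-one | O=C1OC[C@H](Cc2ccccc2)N1C(=O)[C@@H](OCc1ccccc1)[C@H](O)c1ccc(OCc2ccccc2)c(OCc2ccccc2)c1 | intermediate
18 | (2S,3R)-2-(benzyloxy)-3-[3,4-bis(benzyloxy)phenyl]-3-hydroxy-N-methoxy-N-methylpropanamide | CON(C)C(=O)[C@@H](OCc1ccccc1)[C@H](O)c1ccc(OCc2ccccc2)c(OCc2ccccc2)c1 | intermediate
19 | [2,4-bis(benzyloxy)-6-fluorophenyl]lithium | [Li]c1c(F)cc(OCc2ccccc2)cc1OCc1ccccc1 | intermediate (not isolated)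
20 | (2S,3R)-2-(benzyloxy)-1-[2,4-bis(benzyloxy)-6-fluorophenyl]-3-[3,4-bis(benzyloxy)phenyl]-3-hydroxypropan-1-one | O=C(c1c(F)cc(OCc2ccccc2)cc1OCc1ccccc1)[C@@H](OCc1ccccc1)[C@H](O)c1ccc(OCc2ccccc2)c(OCc2ccccc2)c1 | intermediate
21 | O-diethylboryl derivative of 20 (boron chelated to the ketone) | O=C(c1c(F)cc(OCc2ccccc2)cc1OCc1ccccc1)[C@@H](OCc1ccccc1)[C@H](OB(CC)CC)c1ccc(OCc2ccccc2)c(OCc2ccccc2)c1 | intermediate (not isolated)
22 | (1S,2S,3R)-2-(benzyloxy)-1-[2,4-bis(benzyloxy)-6-fluorophenyl]-3-[3,4-bis(benzyloxy)phenyl]propane-1,3-diol (all-syn) | O[C@@H](c1c(F)cc(OCc2ccccc2)cc1OCc1ccccc1)[C@@H](OCc1ccccc1)[C@H](O)c1ccc(OCc2ccccc2)c(OCc2ccccc2)c1 | intermediate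
23 | dipotassium dialkoxide of 22 | [K+].[K+].[O-][C@@H](c1c(F)cc(OCc2ccccc2)cc1OCc1ccccc1)[C@@H](OCc1ccccc1)[C@H]([O-])c1ccc(OCc2ccccc2)c(OCc2ccccc2)c1 | intermediate (not isolated)
24 | (2R,3R,4S)-3,5,7-tris(benzyloxy)-2-[3,4-bis(benzyloxy)phenyl]chroman-4-ol (2,3-cis-3,4-trans, 4β-ol) | O[C@H]1c2c(OCc3ccccc3)cc(OCc3ccccc3)cc2O[C@H](c2ccc(OCc3ccccc3)c(OCc3ccccc3)c2)[C@@H]1OCc1ccccc1 | intermediate
25 | C4 benzylic cation of 24 as its trifluoromethanesulfonate | [CH+]1c2c(OCc3ccccc3)cc(OCc3ccccc3)cc2O[C@H](c2ccc(OCc3ccccc3)c(OCc3ccccc3)c2)[C@@H]1OCc1ccccc1.[O-]S(=O)(=O)C(F)(F)F | intermediate (not isolated)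
26 | methyl ester of 3,5,7,3',4'-penta-O-benzylepicatechin-(4β→8)-5,7,3',4'-tetra-O-benzyl-4β-(carboxymethyl)epicatechin | COC(=O)C[C@H]1c2c(OCc5ccccc5)cc(OCc5ccccc5)c([C@H]3c4c(OCc5ccccc5)cc(OCc5ccccc5)cc4O[C@H](c4ccc(OCc5ccccc5)c(OCc5ccccc5)c4)[C@@H]3OCc5ccccc5)c2O[C@H](c2ccc(OCc5ccccc5)c(OCc5ccccc5)c2)[C@@H]1O | intermediate
27 | 3,5,7,3',4'-penta-O-benzylepicatechin-(4β→8)-5,7,3',4'-tetra-O-benzyl-4β-(carboxymethyl)epicatechin | OC(=O)C[C@H]1c2c(OCc5ccccc5)cc(OCc5ccccc5)c([C@H]3c4c(OCc5ccccc5)cc(OCc5ccccc5)cc4O[C@H](c4ccc(OCc5ccccc5)c(OCc5ccccc5)c4)[C@@H]3OCc5ccccc5)c2O[C@H](c2ccc(OCc5ccccc5)c(OCc5ccccc5)c2)[C@@H]1O | intermediate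
28 | epicatechin-(4β→8)-4β-(carboxymethyl)epicatechin, 2-[(2R,3R,4S)-2-(3,4-dihydroxyphenyl)-8-[(2R,3R,4R)-2-(3,4-dihydroxyphenyl)-3,5,7-trihydroxychroman-4-yl]-3,5,7-trihydroxychroman-4-yl]acetic acid | O=C(O)C[C@H]1c2c(O)cc(O)c([C@H]3c4c(O)cc(O)cc4O[C@H](c4ccc(O)c(O)c4)[C@@H]3O)c2O[C@H](c2ccc(O)c(O)c2)[C@@H]1O | target

Total step count: 14.
Longest linear sequence: 9 steps (steps 6, 7, 8, 9, 10, 11, 12, 13 and 14, from 11).

Steps most likely to fail

Step 11. The displacement may be slow on the electron-rich, carbonyl-free fluoroarene, so that base-induced degradation of the dialkoxide (benzyl ether cleavage, fragmentation) could outrun ring closure. The fallback keeps the same O1–C8a closure but uses copper-catalysed Ullmann-type etherification of an aryl bromide. Commercially available 1,3-bis(benzyloxy)-5-bromobenzene F1 would be iodinated (N-iodosuccinimide, cat. CF3CO2H, MeCN) para to one benzyloxy group to give 1,5-bis(benzyloxy)-3-bromo-2-iodobenzene F2. Selective iodine–magnesium exchange (i-PrMgCl·LiCl, THF, −40 °C) would give [2,4-bis(benzyloxy)-6-bromophenyl]magnesium chloride F3. Addition of F3 to Weinreb amide 18 (hydroxyl first deprotonated with i-PrMgCl) would give the bromo ketone (2S,3R)-2-(benzyloxy)-1-[2,4-bis(benzyloxy)-6-bromophenyl]-3-[3,4-bis(benzyloxy)phenyl]-3-hydroxypropan-1-one F4. Syn reduction as in step 10 would give the all-syn bromo diol 2-(benzyloxy)-1-[2,4-bis(benzyloxy)-6-bromophenyl]-3-[3,4-bis(benzyloxy)phenyl]propane-1,3-diol F5. CuI (10 mol %), 3,4,7,8-tetramethyl-1,10-phenanthroline and Cs2CO3 in toluene at 110 °C should then close ring C. This fallback sets out from 18 and comes back to the route at 24.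

Step 12. The cation may be captured by the free C8/C6 positions of a second molecule of 24 (oligomerisation), and attack of 6 through C6 instead of C8 may compete. The fallback blocks C8 of the electrophile. Compound 24 would be brominated (NBS, CH2Cl2, −78 °C) to 8-bromo-3,5,7,3',4'-penta-O-benzyl-flavan-3,4-diol (4β-ol) F6, whose ring A is blocked and deactivated. Coupling with 6 (1.2 equiv, TMSOTf, CH2Cl2, −78 °C) would give the 8-bromo analogue of 26 F7, and saponification as in step 13 the 8-bromo analogue of 27 F8. Hydrogenolysis over Pd(OH)2 on carbon in the presence of Et3N would remove the bromine together with the benzyl groups. This fallback sets out from 24 and comes back to the route at 28.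

Step 3. Silyl transfer from the ketene acetal to the free 3-OH, elimination to the flav-3-ene, or loss of facial control at C4 may compete with C–C bond formation. The fallback is Hosomi–Sakurai allylation followed by oxidative degradation. Compound 4 with allyltrimethylsilane and TMSOTf (CH2Cl2, −78 °C) would give 4β-allyl-5,7,3',4'-tetra-O-benzylepicatechin F9. Lemieux–Johnson cleavage (OsO4 cat., NaIO4, 2,6-lutidine, dioxane/H2O) would give [5,7,3',4'-tetra-O-benzylepicatechin-4β-yl]acetaldehyde F10. Pinnick oxidation (NaClO2, NaH2PO4, 2-methylbut-2-ene, t-BuOH/H2O) would give [5,7,3',4'-tetra-O-benzylepicatechin-4β-yl]acetic acid F11, and methylation with trimethylsilyldiazomethane in MeOH/toluene would give the methyl ester. This fallback sets out from 4 and comes back to the route at 6.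

Further compounds
F1 | step 11 | 1,3-bis(benzyloxy)-5-bromobenzene | Brc1cc(OCc2ccccc2)cc(OCc2ccccc2)c1
F2 | step 11 | 1,5-bis(benzyloxy)-3-bromo-2-iodobenzene | Brc1cc(OCc2ccccc2)cc(OCc2ccccc2)c1I
F3 | step 11 | [2,4-bis(benzyloxy)-6-bromophenyl]magnesium chloride | Cl[Mg]c1c(Br)cc(OCc2ccccc2)cc1OCc1ccccc1
F4 | step 11 | (2S,3R)-2-(benzyloxy)-1-[2,4-bis(benzyloxy)-6-bromophenyl]-3-[3,4-bis(benzyloxy)phenyl]-3-hydroxypropan-1-one | O=C(c1c(Br)cc(OCc2ccccc2)cc1OCc1ccccc1)[C@@H](OCc1ccccc1)[C@H](O)c1ccc(OCc2ccccc2)c(OCc2ccccc2)c1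
F5 | step 11 | all-syn 2-(benzyloxy)-1-[2,4-bis(benzyloxy)-6-bromophenyl]-3-[3,4-bis(benzyloxy)phenyl]propane-1,3-diol | O[C@@H](c1c(Br)cc(OCc2ccccc2)cc1OCc1ccccc1)[C@@H](OCc1ccccc1)[C@H](O)c1ccc(OCc2ccccc2)c(OCc2ccccc2)c1
F6 | step 12 | 8-bromo-3,5,7-tris(benzyloxy)-2-[3,4-bis(benzyloxy)phenyl]chroman-4-ol (2,3-cis-3,4-trans) | O[C@H]1c2c(OCc3ccccc3)cc(OCc3ccccc3)c(Br)c2O[C@H](c2ccc(OCc3ccccc3)c(OCc3ccccc3)c2)[C@@H]1OCc1ccccc1
F7 | step 12 | 8-bromo analogue of 26 (bromine at C8 of the upper unit) | COC(=O)C[C@H]1c2c(OCc5ccccc5)cc(OCc5ccccc5)c([C@H]3c4c(OCc5ccccc5)cc(OCc5ccccc5)c(Br)c4O[C@H](c4ccc(OCc5ccccc5)c(OCc5ccccc5)c4)[C@@H]3OCc5ccccc5)c2O[C@H](c2ccc(OCc5ccccc5)c(OCc5ccccc5)c2)[C@@H]1O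
F8 | step 12 | 8-bromo analogue of 27 (bromine at C8 of the upper unit) | OC(=O)C[C@H]1c2c(OCc5ccccc5)cc(OCc5ccccc5)c([C@H]3c4c(OCc5ccccc5)cc(OCc5ccccc5)c(Br)c4O[C@H](c4ccc(OCc5ccccc5)c(OCc5ccccc5)c4)[C@@H]3OCc5ccccc5)c2O[C@H](c2ccc(OCc5ccccc5)c(OCc5ccccc5)c2)[C@@H]1O
F9 | step 3 | 4β-allyl-5,7,3',4'-tetra-O-benzylepicatechin | C=CC[C@H]1c2c(OCc3ccccc3)cc(OCc3ccccc3)cc2O[C@H](c2ccc(OCc3ccccc3)c(OCc3ccccc3)c2)[C@@H]1O
F10 | step 3 | [5,7,3',4'-tetra-O-benzylepicatechin-4β-yl]acetaldehyde | O=CC[C@H]1c2c(OCc3ccccc3)cc(OCc3ccccc3)cc2O[C@H](c2ccc(OCc3ccccc3)c(OCc3ccccc3)c2)[C@@H]1O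
F11 | step 3 | [5,7,3',4'-tetra-O-benzylepicatechin-4β-yl]acetic acid | OC(=O)C[C@H]1c2c(OCc3ccccc3)cc(OCc3ccccc3)cc2O[C@H](c2ccc(OCc3ccccc3)c(OCc3ccccc3)c2)[C@@H]1O
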